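## Analysis of the target

Amaurone B joins a 2-methoxy-3,5-dimethyl-4H-pyran-4-one (ring A) through an all-E triene chain to a fully substituted cyclohexane (ring B). The chain carbons are lettered from the pyranone: Ca(Me)=Cb–Cc=Cd–Ce(Me)=Cf. Ring B is numbered so that C1 carries the chain, C2 a methyl group, C3 and C5 are tertiary methyl carbinols, and C4 and C6 carry the acetoxy groups.

All six ring carbons are stereocentres, (1R,2S,3R,4R,5S,6S) in this numbering. The chain on C1 and the methyl on C2 are cis on one face, and the four oxygens on C3 to C6 all sit on the opposite face.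

The sensitive groups are the methoxypyranone (a vinylogous carbonate, labile to acid and strong nucleophiles), the light- and oxygen-sensitive conjugated triene, and the secondary acetates next to free tertiary alcohols. The difficulty is six contiguous stereocentres, two of them tetrasubstituted, on a carbocycle with no carbonyl or heteroatom to steer reagents, followed by union with a fragile polyene.

The plan rests on one feature of ring B: a cis pair of carbon substituents on C1/C2 next to a four-carbon oxygenated run C3–C6 with methyls on C3 and C5. This is the oxidation pattern of a cis-5,6-disubstituted 1,3-dimethylcyclohexa-1,3-diene (C3=C4, C5=C6) oxidised on the face away from its substituents. Such a diene is what thermal 6π ring closure of an (E,Z,E)-triene delivers.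

## Retrosynthetic reasoning

**Acetates.** The two ester C–O bonds at C4 and C6 of 36 are cut last, giving tetraol 35. Secondary hydroxyls are acylated far faster than tertiary ones, so the forward step needs no protecting groups, and no base-labile ester has to survive the olefination or any hydride step.

**Cc=Cd alkene.** 35 is cut at the disubstituted alkene into aldehyde 19 and phosphonium salt 33. This is the only chain alkene without a methyl group, so a Wittig reaction can form it with E control. The cut separates the achiral heterocyclic half from the stereochemically dense half, so the valuable ring fragment meets the pyranone only once.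

**Pyranone fragment.** 33 goes back through bromide 32 and alcohol 31 to silyl ether 30. The Ca=Cb alkene of 30 is opened to aldol 28, and the Ca–Cb bond is cut to ethylpyranone 25 and aldehyde 26. The ethyl CH2 of 25 is the only vinylogously acidic position, so the bond forms at a predictable site and dehydration gives the conjugated E alkene.

**Ring A.** The methyl ether of 25 is removed to hydroxypyranone 24, the lactone C–O bond is opened to diketo ester 23, and the bond between the two ketone-flanked carbons is cut to keto ester 20 and amide 21. The ring is thus assembled from two propionate-level pieces by enolate chemistry.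

**Oxidation level of the chain terminus.** 19 goes back through pentaol 18 to ester 17. The ester is kept as long as possible because it deactivates the Ce=Cf alkene toward both oxidations of the ring. It is reduced before the final acetylation because a hydride would strip acetates.

**C4–O and C5–O.** These two bonds of 17 are cut to the cyclohexene 15. The forward step must add two oxygens to the face that already carries the C3 and C6 oxygens, which calls for a hydroxyl-directed syn-dihydroxylation.

**Absolute configuration.** 15 is traced to racemic diol 14 by removing the acetyl group from O6. The only secondary alcohol of 14 is the handle for an enzymatic kinetic resolution, placed as early as a suitable alcohol exists.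

**C3–O and C6–O.** The cis-1,4-diol of 14 comes from the peroxide bridge of 13, and both C–O bonds are cut to diene 12. A [4+2] photooxygenation adds to the ring diene on the face away from the C1 and C2 substituents and leaves the C4=C5 alkene for the next oxidation.

**C1–C2 bond (the central cut).** Opening 12 between C1 and C2 gives the acyclic tetraenoate 11. Made here, this bond closes the ring and sets the cis C1/C2 relation from alkene geometry alone. The 1,3-methyl pattern and the first three chain carbons are already in place.

**Tetraene.** 11 is cut at its C4=C5 alkene to Z-dienal 6 and allylic phosphonate 9, which comes from 7 via bromide 8. The Z alkene of 6 is traced through alcohol 5 and ester 4 to aldehyde 2 and phosphonate 1, so the one alkene geometry that controls the ring closure is set by a Z-selective olefination.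

## Alternatives that were turned down

**Alternative 1:** Endoperoxide formation as the central step.
- Disconnection: the C3–O and C6–O bonds of ring B, back to the peroxide bridge of endoperoxide A1 and then to the silyl-protected cis-dienyl carbinol A2.
- Forward key step: sensitised photooxygenation of A2, a [4+2] addition across C3 to C6 anti to the C1 and C2 substituents.
- For: two C–O stereocentres are set in one reliable step. A2 has no second alkene that could compete, which is cleaner than the chosen route, where an enoate alkene is present. A2 might be made enantioenriched by an auxiliary- or catalyst-controlled cycloaddition, which would avoid a resolution; on absolute control this alternative is stronger.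
- Against: the step builds no C–C bond and no carbon stereocentre. The hard problem, a cis-5,6-disubstituted diene with the right methyl pattern, is only moved back to the preparation of A2. The chain must then be grown from a one-carbon stub through an aldehyde whose α-carbon is C1, which can epimerise from cis to trans, and two olefinations are needed on the ring fragment.
- Comparison: the chosen route uses the same photooxygenation as a supporting step (step 8) but reaches its diene 12 from acyclic 11 in one thermal step. It pays for this with a racemic ring closure.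

**Alternative 2:** Acylketene–ketene acetal construction of ring A.
- Disconnection: the C3–C4 and O1–C2 bonds of the pyranone, back to dioxinone A4 and ketene acetal A5.
- Forward key step: thermolysis of A4 releases acylketene A6, which is trapped by A5; loss of methanol gives methoxypyranone A3.
- For: the methoxy group is placed at C2 by construction, so the α- versus γ-pyranone question of step 16 does not arise; on regiocontrol this is stronger. A3 is the same compound as 30 and could enter the same endgame.
- Against: the step addresses only the achiral heterocycle and leaves the carbocycle and all six stereocentres unsolved. A4 needs its own multistep preparation, A5 is moisture-sensitive, and the conjugated acylketene A6 can dimerise or add the methanol released. The fragment is no shorter than the five enolate steps from 20 to 30.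
- Comparison: as the centre of a strategy it puts the risk where little is gained. The chosen route spends its key step on the ring and builds ring A in a side branch by routine chemistry.

**Alternative 3:** α-Ketol ring expansion.
- Disconnection: the C2–C3 bond of ring B, back to the ring-contracted acetylcyclopentanol A8, whose C4 carries a hydroxyl and the acetyl group that becomes C3 and its methyl.
- Forward key step: base-mediated α-ketol rearrangement in which C2 migrates from C4 to the acetyl carbonyl carbon, giving cyclohexanone A7 with the C3 carbinol and a C4 ketone.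
- For: cyclopentane chemistry gives well-understood control of the cis C5/C6 diol and the C1/C2 pair. An enantiopure cyclopentene building block could fix the absolute configuration without resolution, which is stronger than the chosen route on that point. The step also creates a tetrasubstituted carbinol.
- Against: the C3 configuration depends on which face of the acetyl carbonyl the migrating carbon reaches, that is, on the conformation of a chelated ketol, and the substrate does not secure it. The rearrangement is reversible, A7 is itself an α-ketol that can shift again, and the oxygenated quaternary C5 can compete as migrating group. C4 then needs a face-selective reduction between two quaternary centres. The chain must be grown from a benzyloxymethyl stub, and benzyl and acetonide groups add protecting-group steps.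
- Comparison: a long linear sequence to A8 and as many steps after A7, against one pericyclic step and three oxidations without ring protecting groups in the chosen route.

Key step: step 7

Remark on the chemistry: the ring closure of step 7 gives a racemate, so 12, 13 and 14 are racemic and drawn as the enantiomer carried on; for step 10 the lipase is assumed to follow Kazlauskas' rule with the branched ring carbon C1 as the large substituent of the C6 carbinol, which makes the needed (6S)-alcohol the fast-reacting one.

## Route

**Step 1**
Reactants: 1 methyl 2-[bis(2,2,2-trifluoroethoxy)phosphoryl]propanoate; 2 (2E)-2-methylbut-2-enal (tiglaldehyde)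
Product: 4 methyl (2Z,4E)-2,4-dimethylhexa-2,4-dienoate, via potassium carbanion of the phosphonate 3 (not isolated)
Conditions: KN(SiMe3)2, 18-crown-6, THF, −78 °C; then 2, −78 °C
Reagents that add atoms: none
Why: Still–Gennari olefination; the electron-poor bis(trifluoroethyl) phosphonate eliminates quickly from the kinetically formed adduct, which should give the Z trisubstituted enoate while the E alkene of 2 is untouched.

**Step 2**
Reactants: 4 methyl (2Z,4E)-2,4-dimethylhexa-2,4-dienoate
Product: 5 (2Z,4E)-2,4-dimethylhexa-2,4-dien-1-ol
Conditions: i-Bu2AlH, CH2Cl2, −78 °C; aq. KNaC4H4O6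
Reagents that add atoms: none
Why: 1,2-Reduction of the conjugated ester by the aluminium hydride at low temperature leaves both alkene geometries intact.

**Step 3**
Reactants: 5 (2Z,4E)-2,4-dimethylhexa-2,4-dien-1-ol
Product: 6 (2Z,4E)-2,4-dimethylhexa-2,4-dienal
Conditions: MnO2, CH2Cl2, 0 °C, dark; used at once
Reagents that add atoms: none
Why: Allylic oxidation on MnO2 under neutral conditions, chosen because the Z α-methyl enal isomerises with acid, base or light.

**Step 4**
Reactants: 7 ethyl (2E)-2-methylbut-2-enoate (ethyl tiglate)
Product: 8 ethyl (2E)-4-bromo-2-methylbut-2-enoate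
Conditions: N-bromosuccinimide, AIBN (cat.), PhCF3, reflux
Reagents that add atoms: N-bromosuccinimide, O=C1CCC(=O)N1Br
Why: Wohl–Ziegler bromination; hydrogen abstraction at the γ-methyl gives the ester-conjugated allyl radical, and the minor 2-(bromomethyl) isomer is removed by distillation.

**Step 5**
Reactants: 8 ethyl (2E)-4-bromo-2-methylbut-2-enoate
Product: 9 ethyl (2E)-4-(diethoxyphosphoryl)-2-methylbut-2-enoate
Conditions: P(OEt)3, neat, 130 °C
Reagents that add atoms: triethyl phosphite, CCOP(OCC)OCC
Why: Michaelis–Arbuzov reaction of a primary allylic bromide.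

**Step 6**
Reactants: 9 ethyl (2E)-4-(diethoxyphosphoryl)-2-methylbut-2-enoate; 6 (2Z,4E)-2,4-dimethylhexa-2,4-dienal
Product: 11 ethyl (2E,4E,6Z,8E)-2,6,8-trimethyldeca-2,4,6,8-tetraenoate, via lithiated allylic phosphonate 10 (not isolated)
Conditions: LiN(SiMe3)2, THF, −78 °C; then 6, −78 → 0 °C; cold work-up, used directly
Reagents that add atoms: none
Why: Vinylogous Horner–Wadsworth–Emmons olefination; the ester-stabilised allyl anion reacts at the carbon next to phosphorus and the reversible addition should give the new C4=C5 alkene E, while low temperature and the absence of excess base preserve the Z alkene brought in by 6.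

**Step 7**
Reactants: 11 ethyl (2E,4E,6Z,8E)-2,6,8-trimethyldeca-2,4,6,8-tetraenoate
Product: 12 ethyl (2E)-2-methyl-3-[(1R*,6S*)-3,5,6-trimethylcyclohexa-2,4-dien-1-yl]prop-2-enoate (cis, racemic)
Conditions: toluene (dilute, degassed), 2,6-di-tert-butyl-4-methylphenol (cat.), dark, 80–110 °C
Reagents that add atoms: none
Why: Thermal 6π electrocyclisation of the triene formed by chain carbons C4 to C9 of 11, the closest known reaction type being the disrotatory closure of (E,Z,E)-hexa-1,3,5-trienes to cis-5,6-disubstituted cyclohexa-1,3-dienes. The six π electrons reorganise suprafacially through a boat-like aromatic transition state in which the new σ bond forms between chain carbons C4 and C9, the later ring carbons C1 and C2. This closes the single six-membered carbocycle in the ground-state-allowed disrotatory mode. Both new stereocentres are fixed relative to each other by orbital symmetry together with the E geometry of the two terminal alkenes: the enoate arm and the methyl group, both outward in the s-cis,s-cis conformer, turn onto the same ring face, so only the cis isomer should form. Since 11 is achiral and no chiral influence is present, 12 is a racemate and the absolute configuration is left to step 10. The periselectivity is built into the substrate: only the triene around the single Z alkene can reach the closing geometry, the triene that includes the enoate alkene has an E central bond, and an eight-electron closure would need two Z bonds. The methyl groups on chain carbons C6 and C8 twist the open triene and should lower the barrier, so that moderate heating in dilute solution suffices and 1,5-hydrogen shifts or Diels–Alder dimerisation of 12 are avoided.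

**Step 8**
Reactants: 12 ethyl (2E)-2-methyl-3-[(1R*,6S*)-3,5,6-trimethylcyclohexa-2,4-dien-1-yl]prop-2-enoate
Product: 13 ethyl (2E)-2-methyl-3-[(1S*,4R*,7R*,8S*)-4,6,8-trimethyl-2,3-dioxabicyclo[2.2.2]oct-5-en-7-yl]prop-2-enoate (racemic; peroxide bridge from C3 to C6, anti to the C1 and C2 substituents)
Conditions: O2, visible light, tetraphenylporphyrin (cat.), CH2Cl2, −40 °C
Reagents that add atoms: oxygen, O=O
Why: [4+2] Cycloaddition of singlet oxygen to the s-cis ring diene on the face away from the substituents on C1 and C2, which sets C3–O and C6–O cis to each other and trans to those substituents; the enoate alkene is too electron-poor for an ene reaction.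

**Step 9**
Reactants: 13 the endoperoxide
Product: 14 ethyl (2E)-3-[(1R*,2S*,5R*,6S*)-2,5-dihydroxy-3,5,6-trimethylcyclohex-3-en-1-yl]-2-methylprop-2-enoate (racemic cis-1,4-diol)
Conditions: thiourea, MeOH, 0 °C → rt
Reagents that add atoms: none
Why: Reduction of the O–O bond by thiourea under neutral conditions keeps both C–O bonds and hence the cis-diol; base is avoided because the peroxide carbon C6 bears a hydrogen and would undergo Kornblum–DeLaMare rearrangement.

**Step 10**
Reactants: 14 the racemic diol
Product: 15 ethyl (2E)-3-[(1R,2S,5R,6S)-2-acetoxy-5-hydroxy-3,5,6-trimethylcyclohex-3-en-1-yl]-2-methylprop-2-enoate (acetate on ring carbon C6, single enantiomer)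
Conditions: lipase PS (Burkholderia cepacia, immobilised), vinyl acetate, t-BuOMe, 35 °C, stopped below half conversion; chromatography
Reagents that add atoms: vinyl acetate, C=COC(C)=O
Why: Lipase-catalysed kinetic resolution by irreversible transesterification; only the secondary C6 hydroxyl can be acylated, and by Kazlauskas' rule the (6S)-enantiomer should react while the mirror-image diol stays behind and is separated.

**Step 11**
Reactants: 15 the monoacetate
Product: 17 ethyl (2E)-3-[(1R,2S,3R,4R,5R,6S)-2-acetoxy-3,4,5-trihydroxy-3,5,6-trimethylcyclohexyl]-2-methylprop-2-enoate, via TMEDA-bound osmate ester of hexavalent osmium 16 (not isolated)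
Conditions: OsO4 (1 equiv), TMEDA, CH2Cl2, −78 °C; then aq. Na2SO3, THF, 60 °C
Reagents that add atoms: osmium tetroxide, O=[Os](=O)(=O)=O
Why: Hydrogen-bond-directed dihydroxylation with the OsO4–diamine complex, which is held by the pseudoaxial C3 hydroxyl and adds to C4=C5 on the oxygen-bearing face, setting C4 and C5 all-cis to C3 and C6; the ester-conjugated alkene is much less nucleophilic, and partial loss of the acetate in the work-up would be harmless because step 12 removes it.

**Step 12**
Reactants: 17 the triol acetate
Product: 18 (1R,2R,3S,4S,5R,6S)-5-[(1E)-3-hydroxy-2-methylprop-1-en-1-yl]-1,3,6-trimethylcyclohexane-1,2,3,4-tetrol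
Conditions: i-Bu2AlH (excess), THF, −78 → 0 °C; aq. KNaC4H4O6, continuous extraction
Reagents that add atoms: none
Why: Hydride reduction of the enoate to the allylic alcohol; the resolving acetate is cleaved in the same operation, which is why the final acetates are introduced only after this step.

**Step 13**
Reactants: 18 the pentaol
Product: 19 (2E)-2-methyl-3-[(1R,2S,3S,4R,5R,6S)-2,3,4,5-tetrahydroxy-3,5,6-trimethylcyclohexyl]prop-2-enal
Conditions: MnO2, acetone, rt
Reagents that add atoms: none
Why: MnO2 oxidises only the primary allylic alcohol and leaves the saturated secondary and tertiary ring hydroxyls; the E geometry keeps the aldehyde from closing a lactol onto the C6 hydroxyl.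

**Step 14**
Reactants: 20 methyl 2-methyl-3-oxopentanoate; 21 N-methoxy-N-methylpropanamide
Product: 23 methyl 2,4-dimethyl-3,5-dioxoheptanoate (mixture of diastereomers and enol forms), via sodium lithium dienolate 22 (not isolated)
Conditions: NaH, THF, 0 °C; n-BuLi, 0 °C; then 21, −78 → 0 °C; aq. HCl
Reagents that add atoms: none
Why: γ-Acylation of a β-keto ester dianion at its more basic terminal carbanion; the Weinreb amide adds once and the chelated adduct survives until work-up, so no over-addition occurs.

**Step 15**
Reactants: 23 the diketo ester
Product: 24 6-ethyl-4-hydroxy-3,5-dimethyl-2H-pyran-2-one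
Conditions: DBU, toluene, 80 °C; aq. HCl
Reagents that add atoms: none
Why: Base-mediated lactonisation of the enolised 5-ketone onto the methyl ester gives the aromatic 4-hydroxy-2-pyranone.

**Step 16**
Reactants: 24 the hydroxypyranone
Product: 25 2-ethyl-6-methoxy-3,5-dimethyl-4H-pyran-4-one
Conditions: MeOSO2CF3, CH2Cl2, rt; then aq. NaHCO3
Reagents that add atoms: methyl trifluoromethanesulfonate, COS(=O)(=O)C(F)(F)F
Why: Hard O-methylation at the lactone carbonyl oxygen, the most electron-rich site of the vinylogous acid; loss of the proton from the resulting 4-hydroxypyrylium ion gives the 2-methoxy-4-pyranone, not the 4-methoxy-2-pyranone.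

**Step 17**
Reactants: 25 the ethylpyranone; 26 2-[(tert-butyldimethylsilyl)oxy]acetaldehyde
Product: 28 2-{4-[(tert-butyldimethylsilyl)oxy]-3-hydroxybutan-2-yl}-6-methoxy-3,5-dimethyl-4H-pyran-4-one (diastereomer mixture), via lithium dienolate of the ethylpyranone 27 (not isolated)
Conditions: LiN(SiMe3)2, THF, −78 °C; then 26; AcOH, −78 °C
Reagents that add atoms: none
Why: Vinylogous aldol addition; the ethyl CH2 is the only vinylogously acidic position of 25 and its dienolate reacts with the aldehyde at that carbon, and the two new stereocentres are erased in the next step.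

**Step 18**
Reactants: 28 the aldol adduct
Product: 30 2-{(2E)-4-[(tert-butyldimethylsilyl)oxy]but-2-en-2-yl}-6-methoxy-3,5-dimethyl-4H-pyran-4-one, via secondary mesylate 29 (not isolated)
Conditions: MsCl, Et3N, CH2Cl2, 0 °C; then DBU, rt
Reagents that add atoms: none
Why: E1cB elimination through the vinylogous enolate gives the pyranone-conjugated trisubstituted alkene Ca=Cb, expected as the E isomer, which keeps the ring and the CH2O group apart.

**Step 19**
Reactants: 30 the silyl ether
Product: 31 2-[(2E)-4-hydroxybut-2-en-2-yl]-6-methoxy-3,5-dimethyl-4H-pyran-4-one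
Conditions: Bu4NF, AcOH, THF, 0 °C
Reagents that add atoms: none
Why: Fluoride-induced cleavage of the primary silyl ether; the acetic acid buffer protects the methoxypyranone from alkoxide.

**Step 20**
Reactants: 31 the allylic alcohol
Product: 32 2-[(2E)-4-bromobut-2-en-2-yl]-6-methoxy-3,5-dimethyl-4H-pyran-4-one
Conditions: CBr4, PPh3, CH2Cl2, 0 °C
Reagents that add atoms: carbon tetrabromide, BrC(Br)(Br)Br
Why: Appel bromination of a primary allylic alcohol under neutral conditions, without allylic transposition because the alkene stays conjugated to the pyranone.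

**Step 21**
Reactants: 32 the allylic bromide
Product: 33 tributyl[(2E)-3-(6-methoxy-3,5-dimethyl-4-oxo-4H-pyran-2-yl)but-2-en-1-yl]phosphonium bromide
Conditions: PBu3, MeCN, rt
Reagents that add atoms: tributylphosphine, CCCCP(CCCC)CCCC
Why: SN2 quaternisation of the phosphine by the primary allylic bromide.

**Step 22**
Reactants: 33 the phosphonium bromide; 19 the tetraol aldehyde
Product: 35 2-methoxy-3,5-dimethyl-6-{(2E,4E,6E)-6-methyl-7-[(1R,2S,3S,4R,5R,6S)-2,3,4,5-tetrahydroxy-3,5,6-trimethylcyclohexyl]hepta-2,4,6-trien-2-yl}-4H-pyran-4-one, via tributylphosphonium ylide 34 (not isolated)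
Conditions: KOC(CH3)3 (1 equiv), THF, −78 → 0 °C; then 19, THF, −78 °C → rt, dark
Reagents that add atoms: none
Why: Wittig olefination with an allylic trialkylphosphonium ylide, a reagent class that gives E alkenes with enals; the pyranone-conjugated ylide is too weakly basic to deprotonate the ring hydroxyls, and the Ca=Cb and Ce=Cf geometries are carried in unchanged.

**Step 23**
Reactants: 35 the tetraol
Product: 36 amaurone B, (1S,2S,3R,4R,5S,6R)-2,4-dihydroxy-6-[(1E,3E,5E)-6-(6-methoxy-3,5-dimethyl-4-oxo-4H-pyran-2-yl)-2-methylhepta-1,3,5-trien-1-yl]-2,4,5-trimethylcyclohexane-1,3-diyl diacetate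
Conditions: Ac2O, pyridine, 4-(dimethylamino)pyridine (cat.), CH2Cl2, 0 °C → rt, dark
Reagents that add atoms: acetic anhydride, CC(=O)OC(C)=O
Why: Acylation of the two equatorial secondary hydroxyls on C4 and C6; the axial tertiary hydroxyls on C3 and C5 are far slower and should stay free under these mild conditions.

## Compound list

1 | methyl 2-[bis(2,2,2-trifluoroethoxy)phosphoryl]propanoate | COC(=O)C(C)P(=O)(OCC(F)(F)F)OCC(F)(F)F | starting material
2 | (2E)-2-methylbut-2-enal | C/C=C(\C)C=O | starting material
3 | potassium carbanion of phosphonate 1 | COC(=O)[C-](C)P(=O)(OCC(F)(F)F)OCC(F)(F)F.[K+] | intermediate (not isolated)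
4 | methyl (2Z,4E)-2,4-dimethylhexa-2,4-dienoate | COC(=O)/C(C)=C\C(C)=C\C | intermediate
5 | (2Z,4E)-2,4-dimethylhexa-2,4-dien-1-ol | OC/C(C)=C\C(C)=C\C | intermediate
6 | (2Z,4E)-2,4-dimethylhexa-2,4-dienal | O=C/C(C)=C\C(C)=C\C | intermediate
7 | ethyl (2E)-2-methylbut-2-enoate | CCOC(=O)/C(C)=C/C | starting material
8 | ethyl (2E)-4-bromo-2-methylbut-2-enoate | CCOC(=O)/C(C)=C/CBr | intermediate
9 | ethyl (2E)-4-(diethoxyphosphoryl)-2-methylbut-2-enoate | CCOC(=O)/C(C)=C/CP(=O)(OCC)OCC | intermediate
10 | lithium carbanion of phosphonate 9 | CCOC(=O)/C(C)=C/[CH-]P(=O)(OCC)OCC.[Li+] | intermediate (not isolated)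
11 | ethyl (2E,4E,6Z,8E)-2,6,8-trimethyldeca-2,4,6,8-tetraenoate | CCOC(=O)/C(C)=C/C=C/C(C)=C\C(C)=C\C | intermediate
12 | ethyl (2E)-2-methyl-3-[(1R*,6S*)-3,5,6-trimethylcyclohexa-2,4-dien-1-yl]prop-2-enoate (racemic, drawn as the 1R,6S enantiomer) | CCOC(=O)/C(C)=C/[C@@H]1[C@H](C)C(C)=CC(C)=C1 | intermediate
13 | ethyl (2E)-2-methyl-3-[(1S*,4R*,7R*,8S*)-4,6,8-trimethyl-2,3-dioxabicyclo[2.2.2]oct-5-en-7-yl]prop-2-enoate (racemic, drawn as the enantiomer carried on) | CCOC(=O)/C(C)=C/[C@@H]1[C@H](C)[C@]2(C)C=C(C)[C@H]1OO2 | intermediate
14 | ethyl (2E)-3-[(1R*,2S*,5R*,6S*)-2,5-dihydroxy-3,5,6-trimethylcyclohex-3-en-1-yl]-2-methylprop-2-enoate (racemic, drawn as the enantiomer carried on) | CCOC(=O)/C(C)=C/[C@@H]1[C@H](C)[C@@](C)(O)C=C(C)[C@H]1O | intermediate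
15 | ethyl (2E)-3-[(1R,2S,5R,6S)-2-acetoxy-5-hydroxy-3,5,6-trimethylcyclohex-3-en-1-yl]-2-methylprop-2-enoate | CCOC(=O)/C(C)=C/[C@@H]1[C@H](C)[C@@](C)(O)C=C(C)[C@H]1OC(C)=O | intermediate
16 | TMEDA-bound dioxo osmate ester (hexavalent osmium) across ring carbons C4 and C5 of 15 | CCOC(=O)/C(C)=C/[C@@H]1[C@H](C)[C@@](C)(O)[C@H]2O[Os-2]3(=O)(=O)([N+](C)(C)CC[N+]3(C)C)O[C@@]2(C)[C@H]1OC(C)=O | intermediate (not isolated)
17 | ethyl (2E)-3-[(1R,2S,3R,4R,5R,6S)-2-acetoxy-3,4,5-trihydroxy-3,5,6-trimethylcyclohexyl]-2-methylprop-2-enoate | CCOC(=O)/C(C)=C/[C@@H]1[C@H](C)[C@@](C)(O)[C@@H](O)[C@@](C)(O)[C@H]1OC(C)=O | intermediate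
18 | (1R,2R,3S,4S,5R,6S)-5-[(1E)-3-hydroxy-2-methylprop-1-en-1-yl]-1,3,6-trimethylcyclohexane-1,2,3,4-tetrol | OC/C(C)=C/[C@@H]1[C@H](C)[C@@](C)(O)[C@@H](O)[C@@](C)(O)[C@H]1O | intermediate
19 | (2E)-2-methyl-3-[(1R,2S,3S,4R,5R,6S)-2,3,4,5-tetrahydroxy-3,5,6-trimethylcyclohexyl]prop-2-enal | O=C/C(C)=C/[C@@H]1[C@H](C)[C@@](C)(O)[C@@H](O)[C@@](C)(O)[C@H]1O | intermediate
20 | methyl 2-methyl-3-oxopentanoate | CCC(=O)C(C)C(=O)OC | starting material
21 | N-methoxy-N-methylpropanamide | CCC(=O)N(C)OC | starting material
22 | sodium lithium dienolate of 20 | CC=C([O-])C(C)=C([O-])OC.[Na+].[Li+] | intermediate (not isolated)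
23 | methyl 2,4-dimethyl-3,5-dioxoheptanoate | CCC(=O)C(C)C(=O)C(C)C(=O)OC | intermediate
24 | 6-ethyl-4-hydroxy-3,5-dimethyl-2H-pyran-2-one | CCc1oc(=O)c(C)c(O)c1C | intermediate
25 | 2-ethyl-6-methoxy-3,5-dimethyl-4H-pyran-4-one | CCc1oc(OC)c(C)c(=O)c1C | intermediate
26 | 2-[(tert-butyldimethylsilyl)oxy]acetaldehyde | CC(C)(C)[Si](C)(C)OCC=O | starting material
27 | lithium dienolate of 25 | CC=C1OC(OC)=C(C)C([O-])=C1C.[Li+] | intermediate (not isolated)
28 | 2-{4-[(tert-butyldimethylsilyl)oxy]-3-hydroxybutan-2-yl}-6-methoxy-3,5-dimethyl-4H-pyran-4-one (diastereomer mixture) | COc1oc(C(C)C(O)CO[Si](C)(C)C(C)(C)C)c(C)c(=O)c1C | intermediate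
29 | methanesulfonate of 28 | COc1oc(C(C)C(CO[Si](C)(C)C(C)(C)C)OS(C)(=O)=O)c(C)c(=O)c1C | intermediate (not isolated)
30 | 2-{(2E)-4-[(tert-butyldimethylsilyl)oxy]but-2-en-2-yl}-6-methoxy-3,5-dimethyl-4H-pyran-4-one | COc1oc(/C(C)=C/CO[Si](C)(C)C(C)(C)C)c(C)c(=O)c1C | intermediate
31 | 2-[(2E)-4-hydroxybut-2-en-2-yl]-6-methoxy-3,5-dimethyl-4H-pyran-4-one | COc1oc(/C(C)=C/CO)c(C)c(=O)c1C | intermediate
32 | 2-[(2E)-4-bromobut-2-en-2-yl]-6-methoxy-3,5-dimethyl-4H-pyran-4-one | COc1oc(/C(C)=C/CBr)c(C)c(=O)c1C | intermediate
33 | tributyl[(2E)-3-(6-methoxy-3,5-dimethyl-4-oxo-4H-pyran-2-yl)but-2-en-1-yl]phosphonium bromide | COc1oc(/C(C)=C/C[P+](CCCC)(CCCC)CCCC)c(C)c(=O)c1C.[Br-] | intermediate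
34 | ylide of 33 | COc1oc(/C(C)=C/C=P(CCCC)(CCCC)CCCC)c(C)c(=O)c1C | intermediate (not isolated)
35 | 2-methoxy-3,5-dimethyl-6-{(2E,4E,6E)-6-methyl-7-[(1R,2S,3S,4R,5R,6S)-2,3,4,5-tetrahydroxy-3,5,6-trimethylcyclohexyl]hepta-2,4,6-trien-2-yl}-4H-pyran-4-one | COc1oc(/C(C)=C/C=C/C(C)=C/[C@@H]2[C@H](C)[C@@](C)(O)[C@@H](O)[C@@](C)(O)[C@H]2O)c(C)c(=O)c1C | intermediate
36 | amaurone B | COc1oc(/C(C)=C/C=C/C(C)=C/[C@@H]2[C@H](C)[C@@](C)(O)[C@@H](OC(C)=O)[C@@](C)(O)[C@H]2OC(C)=O)c(C)c(=O)c1C | target

## Step count and least certain steps

Total step count: 23. Longest linear sequence: 13 steps (steps 1, 2, 3, 6, 7, 8, 9, 10, 11, 12, 13, 22, 23).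

**Step 7 (key step).** The most likely failure is loss of the Z geometry of the central alkene before closure, by light, traces of acid, or already at the stage of enal 6. That leaves all-E tetraene that cannot reach the closing conformation. If long heating is needed, 1,5-hydrogen shifts could also move the ring diene out of the C3–C6 positions.
Fallback: the triene is generated and closed in one flask by a Stille coupling, so that the Z alkene comes from a configurationally stable vinyl iodide. Setting out from 2, Stork–Zhao-type olefination with the α-iodo ylide from ethyltriphenylphosphonium bromide (n-BuLi, I2, then NaN(SiMe3)2) should give (2Z,4E)-2-iodo-4-methylhexa-2,4-diene F1. Commercial (2E)-3-(tributylstannyl)prop-2-en-1-ol is oxidised with MnO2 to (2E)-3-(tributylstannyl)prop-2-enal F2, and Wittig reaction with ethyl 2-(triphenylphosphoranylidene)propanoate gives ethyl (2E,4E)-2-methyl-5-(tributylstannyl)penta-2,4-dienoate F3. Coupling of F1 and F3 with Pd(PPh3)4 (zerovalent palladium), CuI and CsF in DMF at 45 °C forms 11, which on warming closes in the same flask and returns to the route at 12.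

**Step 10.** The carbinol carbon C6 is flanked on both sides by substituted carbons, so acylation may be slow and the two enantiomers poorly discriminated. The acetate would then have insufficient enantiomeric purity, and the sense of the preference is also not certain.
Fallback: a covalent resolution. Setting out from 14, esterification of the C6 hydroxyl with (S)-2-methoxy-2-phenylacetic acid (dicyclohexylcarbodiimide, 4-(dimethylamino)pyridine, CH2Cl2) gives two diastereomers that are separated by chromatography or crystallisation. The one from the (1R,2S,5R,6S)-alcohol is the (S)-O-methylmandelate F4. Dihydroxylation under the conditions of step 11 gives the triol ester F5, and the hydride reduction of step 12 cleaves both esters and returns to the route at 18.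

**Step 11.** Only one hydroxyl is free to hydrogen-bond to the osmium–diamine complex, so facial selectivity may erode toward attack on the face away from the oxygens under steric control. Osmylation of the enoate alkene may also compete.
Fallback: a Woodward cis-hydroxylation, which places the cis-diol on the face opposite to the one an electrophile attacks and does not touch the electron-poor enoate. Setting out from 15, I2 and AgOAc in wet acetic acid, then heating, should proceed via trans iodoacetoxylation (acetate at the tertiary C5) and neighbouring-group displacement of iodide to an acetoxonium ion on the oxygen-bearing face. Hydrolysis gives the hydroxy acetate, drawn as the 4,6-diacetate ethyl ester F6. The hydride reduction of step 12 removes all acetyl groups and returns to the route at 18.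

**Step 22.** The new Cc=Cd alkene may form as an E/Z mixture, and the polar tetraol may react sluggishly with the ylide.
Fallback: a Julia–Kocienski olefination. Setting out from 31, Mitsunobu reaction with 1-phenyl-1H-tetrazole-5-thiol (PPh3, diisopropyl azodicarboxylate) gives the 1-phenyltetrazol-5-yl allyl sulfide F7. Oxidation with H2O2 and (NH4)6Mo7O24 in ethanol gives the 1-phenyltetrazol-5-yl allyl sulfone F8. Deprotonation with KN(SiMe3)2 in 1,2-dimethoxyethane at −60 °C and addition of 19 returns to the route at 35.

## Further compounds

F1 | step 7 | (2Z,4E)-2-iodo-4-methylhexa-2,4-diene | C/C=C(\C)/C=C(\I)C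
F2 | step 7 | (2E)-3-(tributylstannyl)prop-2-enal | O=C/C=C/[Sn](CCCC)(CCCC)CCCC
F3 | step 7 | ethyl (2E,4E)-2-methyl-5-(tributylstannyl)penta-2,4-dienoate | CCOC(=O)/C(C)=C/C=C/[Sn](CCCC)(CCCC)CCCC
F4 | step 10 | (S)-O-methylmandelate of the (1R,2S,5R,6S)-enantiomer of 14 at the C6 hydroxyl | CCOC(=O)/C(C)=C/[C@@H]1[C@H](C)[C@@](C)(O)C=C(C)[C@H]1OC(=O)[C@@H](OC)c1ccccc1
F5 | step 10 | (S)-O-methylmandelate of the all-cis C3,C4,C5-triol ethyl ester | CCOC(=O)/C(C)=C/[C@@H]1[C@H](C)[C@@](C)(O)[C@@H](O)[C@@](C)(O)[C@H]1OC(=O)[C@@H](OC)c1ccccc1
F6 | step 11 | ethyl (2E)-3-[all-cis 4,6-diacetoxy-3,5-dihydroxy ring B]-2-methylprop-2-enoate (ring carbons numbered as in the target) | CCOC(=O)/C(C)=C/[C@@H]1[C@H](C)[C@@](C)(O)[C@@H](OC(C)=O)[C@@](C)(O)[C@H]1OC(C)=O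
F7 | step 22 | 2-methoxy-3,5-dimethyl-6-{(2E)-4-[(1-phenyl-1H-tetrazol-5-yl)sulfanyl]but-2-en-2-yl}-4H-pyran-4-one | COc1oc(/C(C)=C/CSc2nnnn2-c2ccccc2)c(C)c(=O)c1C
F8 | step 22 | 2-methoxy-3,5-dimethyl-6-{(2E)-4-[(1-phenyl-1H-tetrazol-5-yl)sulfonyl]but-2-en-2-yl}-4H-pyran-4-one | COc1oc(/C(C)=C/CS(=O)(=O)c2nnnn2-c2ccccc2)c(C)c(=O)c1C
A1 | alternative 1 | endoperoxide bridging C3 and C6 with a silyloxymethyl group on C1 | CC(C)(C)[Si](C)(C)OC[C@@H]1[C@H](C)[C@]2(C)C=C(C)[C@H]1OO2
A2 | alternative 1 | tert-butyldimethylsilyl ether of (cis-3,5,6-trimethylcyclohexa-2,4-dien-1-yl)methanol | CC(C)(C)[Si](C)(C)OC[C@@H]1[C@H](C)C(C)=CC(C)=C1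
A3 | alternative 2 | 2-methoxy-3,5-dimethyl-6-[(E)-4-(tert-butyldimethylsilyloxy)but-2-en-2-yl]-4H-pyran-4-one | COc1oc(/C(C)=C/CO[Si](C)(C)C(C)(C)C)c(C)c(=O)c1C
A4 | alternative 2 | 2,2,5-trimethyl-6-[(E)-4-(tert-butyldimethylsilyloxy)but-2-en-2-yl]-4H-1,3-dioxin-4-one | CC1=C(/C(C)=C/CO[Si](C)(C)C(C)(C)C)OC(C)(C)OC1=O
A5 | alternative 2 | 1,1-dimethoxyprop-1-ene | CC=C(OC)OC
A6 | alternative 2 | acylketene from A4 | O=C=C(C)C(=O)/C(C)=C/CO[Si](C)(C)C(C)(C)C
A7 | alternative 3 | ring-expanded cyclohexanone with C3 carbinol, C4 ketone and C5,C6 acetonide | c1ccccc1COC[C@@H]1[C@H](C)[C@@](C)(O)C(=O)[C@@]2(C)OC(C)(C)O[C@@H]12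
A8 | alternative 3 | 1-acetylcyclopentanol precursor (ring atoms C4, C5, C6, C1, C2; C4 hydroxyl drawn cis to the acetonide oxygens) | c1ccccc1COC[C@@H]1[C@H](C)[C@](O)(C(C)=O)[C@@]2(C)OC(C)(C)O[C@@H]12
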